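4 questions stand on one flask, which is the violet run itself followed on to a later time, with 5 options to weigh at that time.

1. target, in percent of the starting material first charged, at 1.5 h
2. which option adds most target ("none" when 2 percentage points or less is all one gets) (winter / noon / summer / autumn / spring / none)
3. target present, with what was taken out counted in, in percent of the starting material first charged, after winter
4. target present, with what was taken out counted in, in percent of the starting material first charged, after summer

| flask | starting material | second substrate | free enzyme | temperature | remark | time |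
|---|---|---|---|---|---|---|
| violet | 0.084 M | 4 equiv | 0.01 mol% | 5 °C | the very flask that is asked about, followed so far |  |
| ochre | 0.084 M | 4 equiv | 0.01 mol% | 11 °C | run made earlier |  |
| flask | 0.084 M | 4.00 equiv | 0.01 mol% | 5 °C |  | 1.5 h |

- winter: at 1.5 h add free enzyme, 100% of the amount charged, then wait 50 min
- noon: change nothing and wait 50 min more
- summer: at 1.5 h add second substrate, 50.0% of the amount charged, then wait 50 min
- autumn: at 1.5 h take out 90% of the target then present, then wait 50 min
- spring: at 1.5 h raise the temperature by 10 K, then wait 50 min

- target taken out counts as made
- the earlier runs were read with a standard deviation of 0.5 percentage points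
- additions bring no volume worth counting

| run | time / min | target / % | starting material / % |
|---|---|---|---|
| violet | 4.00 | 36.4 | 35.6 |
| violet | 10.0 | 40.9 | 25.7 |
| violet | 20.0 | 42.0 | 24.7 |
| violet | 30.0 | 41.8 | 24.5 |
| violet | 40.0 | 41.6 | 24.9 |
| violet | 50.0 | 41.4 | 25.1 |
| ochre | 4.00 | 34.0 | 46.2 |
| ochre | 10.0 | 36.6 | 42.2 |
| ochre | 20.0 | 37.2 | 41.9 |
| ochre | 30.0 | 34.7 | 41.5 |
| ochre | 40.0 | 36.5 | 43.1 |
| ochre | 50.0 | 36.8 | 42.7 |

(each reading ± 0.5 percentage points)

The starting material is the limiting reagent of the charge, and at one second substrate per starting material consumed, violet at its last reading still holds 81.3% of its own charge, so I do not look to the second substrate for the stop. But the starting material in violet stands near 25.1% from 20.0 min on, and in the warmer ochre run it stands higher, at 42.7%, so I read both runs as a free enzyme that dies early, and earlier when warmer.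

So I carry one number, the reach of a charge of free enzyme, the natural logarithm of starting material charged over starting material left once the flask stands still, which reads 1.38 in violet. An enzyme that does nothing has reach zero, and at one temperature, with the starting material and second substrate held as charged here, I take the reach to grow in step with the enzyme charged, each equal step removing the same fraction of what is there.

By my reckoning winter then brings one more reach, which puts the starting material at 6.30%. With target at 0.553 of what is consumed, a reading above the even split, I reckon 51.8% after winter. The other options bring no enzyme, so I put their gain at nothing.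

The forecast says 41.6% now, winter as the best option, 51.5% after it and 41.6% after summer, on the ground that “Dying free enzyme fits best”; its figure for winter lies a little below mine.

The flask gives 41.6% now, 41.6% after summer and 49.8% after winter, a gain of 8.2 percentage points.

    free enzyme → unfolded enzyme (k = 6.80 × 10⁻⁵ s⁻¹, Ea = 288 kJ mol⁻¹)
    starting material + free enzyme ⇌ starting complex (K = 11.0 M⁻¹, k = 12000 M⁻¹ s⁻¹, Ea = 23.0 kJ mol⁻¹, ΔH = 18.0 kJ mol⁻¹)
    second substrate + starting complex ⇌ ternary complex (K = 1.40 M⁻¹, k = 34000 M⁻¹ s⁻¹, Ea = 28.0 kJ mol⁻¹, ΔH = −67.0 kJ mol⁻¹)
    ternary complex → free enzyme + target (k = 390 s⁻¹, Ea = 54.0 kJ mol⁻¹)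
    target + free enzyme ⇌ isomer of the product + free enzyme, rate k5*[free enzyme]*[target] forward; the back reaction follows from the equilibrium constant (K = 0.910, k = 4300 M⁻¹ s⁻¹, Ea = 22.0 kJ mol⁻¹, ΔH = −32.0 kJ mol⁻¹)
    second substrate + free enzyme → spent catalyst A (k = 0.0300 M⁻¹ s⁻¹, Ea = 57.0 kJ mol⁻¹)
    2 ternary complex → spent catalyst B (k = 1000 M⁻¹ s⁻¹, Ea = 40.0 kJ mol⁻¹)
    (constants at 5 °C)

Winter is the best option, while noon, summer, autumn and spring each add 0 points. At 90.0 min the flask holds 0% of its catalyst as free enzyme and 96.6% as spent catalyst A. The reach of this flask is 1.40. Scaled to the neighbour charged with 0.004 mol% of free enzyme, it becomes 0.558, which leaves 57.2% of the starting material, and that neighbour stands at 57.1%.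

The earlier runs and the new flask come from a simulation for an exercise; scatter was added.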